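(The data come from a simulation from invented constants; the scatter is artificial.)

Monday's run took J to 104% by 3.00 h on 4.8 equiv of X, far above the 2% of Thursday's run on 0.66 equiv, so for your quick number on cedar we reckon with the X to spare.

| flask | Q | X | remark | time |
|---|---|---|---|---|
| Thursday's | 0.61 M | 0.66 equiv | run made earlier |  |
| Monday's | 0.61 M | 4.8 equiv | run made earlier |  |
| alder | 0.61 M | 1.50 equiv |  | 4.0 h |
| cedar | 0.61 M | 4.00 equiv |  | 4.0 h |
| ash | 0.61 M | 0.500 equiv |  | 4.0 h |

- Thursday's (time / h: J / %, D / %): 0.250: 0, 23; 0.417: 0, 24; 0.833: 0, 29; 1.33: 2, 28; 3.00: 2, 30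
- Monday's (time / h: J / %, D / %): 0.250: 43, 26; 0.667: 75, 10; 1.33: 91, 4; 2.00: 99, 1; 3.00: 104, 0

(scatter of a reading: 2 percentage points)

- which of these holds the largest part of the Q at the end of alder (D / J / Q)
- which of these holds the largest part of the Q at the end of cedar (D / J / Q)
- which of these holds the largest part of the Q at the end of ash (D / J / Q)
- J at the end of cedar, in percent of the Q charged



We assume one X for each step, Q to D and D to J, so two equivalents per J, and call whatever lies beyond that spare. Late in a run with spare X, we expect the part of the charge not yet J, the gap, to shrink at a steady fractional rate: a pseudo-first-order tail. In Monday's run the gap reads 25.0% at 0.667 h and 9.00% at 1.33 h, a rate of 1.54 h⁻¹ with the scatter of those readings. With 2.80 spare, that is 0.550 h⁻¹ per spare equivalent, our tail rate. Carried back to zero time, this tail line of Monday's run meets 69.9%, and we assume cedar's tail line starts there too. Cedar has 2.00 spare, so its gap falls at 1.10 h⁻¹ and after 4.0 h stands at 0.856%, which puts J at 99.1%.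

Your hunch, the forecast, names D for alder, J for cedar and Q for ash, with J at 93% in cedar, and holds that Monday's flask “needs about 3 X per J”. We differ there, and our number stands above yours.

    Q + X → D + L (k = 0.0113 M⁻¹ s⁻¹)
    X + D → J + L (k = 7.96 × 10⁻⁴ M⁻¹ s⁻¹)
    D ⇌ G (K = 1.16, k = 0.0422 s⁻¹)
    X ⇌ E (K = 0.403, k = 0.0512 s⁻¹)

Cedar ends with J at 99.3%. At that time X stands at 35.8% of its own charge and E at 0.352 M, together 2.01 equivalents. Using the tail rate once more: cedar's J stands at 93.0% after 2.00 h, and 1.10 h⁻¹ over the remaining 2.00 h reckons the gap down to 0.778%, which by this reckoning puts J at 99.2%.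

Take cedar stopped at 1.5 h: the same tail line reckons a gap of 13.4%, so J at 86.6%. That flask gives J 87.2%.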